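**Retrosynthetic overview**

1. Drimane numbering is used for the sesquiterpene part: ring A is C1=C2–C3(=O)–C4(Me)2–C5–C10, ring B is C5–C6–C7=C8(Me)–C9(C11H2OAr)–C10(Me). The last disconnections are the ring A enone (C1=C2, intramolecular aldol condensation of a C1 aldehyde with the C3 methyl ketone) and the aryl ether O–C11 (Mitsunobu reaction with isofraxidin).
2. Key disconnection: ring B is a cyclohexene whose C7=C8 double bond lies opposite the C5–C10 fusion bond, a Diels–Alder retron. Cleaving C5–C6 and C9–C10 gives an (E)-3-methylpenta-2,4-dienyl unit (C6 to C9, C11) and an (E)-2-methyl-2-enoate (C10=C5, C1 as carboxyl) that carries the C4(Me)2–C3 chain.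
3. Enabling feature: C11–O on C9 and C1 on C10 are vicinal and syn on ring B, and C1 can pass through the carboxyl level. They are therefore tied as a temporary cis-fused γ-lactone (ester tether), which makes the cycloaddition intramolecular. The trans ring fusion (C5–H anti to C10–Me) is written into the E geometry of an open-chain dienophile; a ring A dienophile could only give the cis fusion.
4. Ring order: ring B together with the temporary lactone ring (key step); then the lactone is opened (lactol, hydrazone) and the aryl ether made; ring A is closed last.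
5. Absolute configuration: the C3 ketone is carried as its (R,R)-hydrobenzoin ketal, which is both protecting group and the covalent handle that turns the two mirror-image cycloadduct cores into separable diastereomers.

Key step: step 8

Remark: the free C11 hydroxyl is syn to C1 and would add to the β-carbon of the ring A enone (intramolecular oxa-Michael addition), so the aryl ether is made before ring A is closed. No facial bias from the remote ketal is counted on in the cycloaddition, so the key step is planned as a cycloaddition with resolution: both cis-fused diastereomers are expected, and only the (3aS,7R,7aR) one is carried on.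

**Route**

Step 1
Reactants: 1 ethyl 2,2-dimethyl-3-oxobutanoate; 2 (1R,2R)-1,2-diphenylethane-1,2-diol
Product: 4 ethyl 2-methyl-2-[(4R,5R)-2-methyl-4,5-diphenyl-1,3-dioxolan-2-yl]propanoate, via hydrobenzoin bis(trimethylsilyl) ether 3 (not isolated)
Conditions: 2, Me3SiCl, Et3N, CH2Cl2, 0 °C to rt, filtration; then 1, Me3SiOTf (5 mol%), CH2Cl2, −20 °C to rt
Reagents that add atoms: none
Why: Silyl-triflate-catalysed ketalisation with a bis-silyl ether is driven by Si–O–Si formation and is suited to a ketone flanked by a quaternary carbon; the diol stereocentres are not touched.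

Step 2
Reactants: 4 ethyl 2-methyl-2-[(4R,5R)-2-methyl-4,5-diphenyl-1,3-dioxolan-2-yl]propanoate
Product: 5 2-methyl-2-[(4R,5R)-2-methyl-4,5-diphenyl-1,3-dioxolan-2-yl]propan-1-ol
Conditions: LiAlH4, THF, 0 °C to rt
Reagents that add atoms: none
Why: Hydride reduction of the ester to the neopentyl alcohol; the ketal is inert to LiAlH4.

Step 3
Reactants: 5 2-methyl-2-[(4R,5R)-2-methyl-4,5-diphenyl-1,3-dioxolan-2-yl]propan-1-ol
Product: 6 2-methyl-2-[(4R,5R)-2-methyl-4,5-diphenyl-1,3-dioxolan-2-yl]propanal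
Conditions: Pr4N[RuO4] (5 mol%), N-methylmorpholine N-oxide, 4 Å molecular sieves, CH2Cl2, rt
Reagents that add atoms: none
Why: Ley–Griffith oxidation gives the non-enolisable neopentyl aldehyde under neutral conditions that spare the acid-labile ketal.

Step 4
Reactants: 6 2-methyl-2-[(4R,5R)-2-methyl-4,5-diphenyl-1,3-dioxolan-2-yl]propanal; 7 ethyl 2-(triphenyl-λ5-phosphanylidene)propanoate
Product: 8 ethyl (2E)-2,4-dimethyl-4-[(4R,5R)-2-methyl-4,5-diphenyl-1,3-dioxolan-2-yl]pent-2-enoate
Conditions: toluene, 110 °C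
Reagents that add atoms: none
Why: Wittig olefination with the stabilised α-methyl ylide should give the trisubstituted enoate with E geometry (ester trans to the quaternary carbon), which later encodes the trans ring fusion.

Step 5
Reactants: 8 ethyl (2E)-2,4-dimethyl-4-[(4R,5R)-2-methyl-4,5-diphenyl-1,3-dioxolan-2-yl]pent-2-enoate
Product: 9 (2E)-2,4-dimethyl-4-[(4R,5R)-2-methyl-4,5-diphenyl-1,3-dioxolan-2-yl]pent-2-enoic acid
Conditions: LiOH, THF/MeOH/H2O, 50 °C; then 1 M HCl to pH 4, 0 °C
Reagents that add atoms: lithium hydroxide, [Li+].[OH-]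
Why: Saponification of the ethyl ester; brief cold acidification leaves the ketal and the alkene geometry intact.

Step 6
Reactants: 10 (2E)-3-methylpent-2-en-4-yn-1-ol
Product: 11 (2E)-3-methylpenta-2,4-dien-1-ol
Conditions: H2 (1 atm), Pd/CaCO3 poisoned with Pb(OAc)2, quinoline, EtOAc, rt
Reagents that add atoms: none
Why: Lindlar semihydrogenation reduces the terminal alkyne to the vinyl group and leaves the trisubstituted E double bond and its geometry untouched.

Step 7
Reactants: 9 (2E)-2,4-dimethyl-4-[(4R,5R)-2-methyl-4,5-diphenyl-1,3-dioxolan-2-yl]pent-2-enoic acid; 11 (2E)-3-methylpenta-2,4-dien-1-ol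
Product: 12 (2E)-3-methylpenta-2,4-dien-1-yl (2E)-2,4-dimethyl-4-[(4R,5R)-2-methyl-4,5-diphenyl-1,3-dioxolan-2-yl]pent-2-enoate
Conditions: DCC, DMAP (10 mol%), CH2Cl2, 0 °C to rt
Reagents that add atoms: none
Why: Steglich esterification joins acid and allylic alcohol under neutral conditions, without allylic transposition or isomerisation of either double bond.

Step 8
Reactants: 12 (2E)-3-methylpenta-2,4-dien-1-yl (2E)-2,4-dimethyl-4-[(4R,5R)-2-methyl-4,5-diphenyl-1,3-dioxolan-2-yl]pent-2-enoate
Product: 13 (3aS,7R,7aR)-4,7a-dimethyl-7-{2-[(4R,5R)-2-methyl-4,5-diphenyl-1,3-dioxolan-2-yl]propan-2-yl}-3a,6,7,7a-tetrahydro-2-benzofuran-1(3H)-one (cis-fused lactone)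
Conditions: 1,2-dichlorobenzene (0.01 M), BHT (0.1 equiv), 180–200 °C, argon; then separation of 13 from the co-formed (3aR,7S,7aS) diastereomer by chromatography on silica gel or crystallisation
Reagents that add atoms: none
Why: On heating, the s-cis diene (C6=C7–C8=C9) and the E-configured trisubstituted enoate (C10=C5) of 12 combine in a concerted, asynchronous intramolecular [4+2] cycloaddition (type 1, ester tether between C11–O and C1), the closest known class being the thermal intramolecular Diels–Alder reaction of pentadienyl acrylates to bicyclic γ-lactones. Ring B closes as a cyclohexene by the [4+2] event itself with C7=C8 generated in place, and the five-membered lactone closes at the same time because the three-atom tether (C11, O, C1) spans the new C9–C10 bond, which also fixes the regiochemistry completely. The quaternary C10 and C5 take their mutual configuration (lactone carbonyl and C4 chain trans, hence the later trans ring fusion) from the E geometry of the dienophile by suprafacial addition, and C9 is set relative to C10 as the cis lactone fusion by the transition state in which the tether carbonyl lies endo under the E-diene. This cis-fused mode is the selectivity the step needs, and the substrate should secure it, because the tether-exo alternative would force both the quaternary C4 substituent and the C10 methyl under the diene and would end in a strained trans-fused γ-lactone. High dilution suppresses intermolecular cycloaddition, and the tether carbonyl is the only activating group, so no other π-bond competes. Neither diene face is preferred, so the two cis-fused cores should form in comparable amounts as diastereomers through the (4R,5R)-ketal; 13 is separated from the (3aR,7S,7aS)-4,7a-dimethyl-7-{2-[(4R,5R)-2-methyl-4,5-diphenyl-1,3-dioxolan-2-yl]propan-2-yl}-3a,6,7,7a-tetrahydro-2-benzofuran-1(3H)-one formed beside it, which is set aside, and the configuration of 13 is assigned relative to the known ketal centres.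

Step 9
Reactants: 13 (3aS,7R,7aR)-4,7a-dimethyl-7-{2-[(4R,5R)-2-methyl-4,5-diphenyl-1,3-dioxolan-2-yl]propan-2-yl}-3a,6,7,7a-tetrahydro-2-benzofuran-1(3H)-one
Product: 14 (3aS,7S,7aR)-4,7a-dimethyl-7-{2-[(4R,5R)-2-methyl-4,5-diphenyl-1,3-dioxolan-2-yl]propan-2-yl}-1,3,3a,6,7,7a-hexahydro-2-benzofuran-1-ol (lactol, mixture of anomers)
Conditions: i-Bu2AlH (1.1 equiv), CH2Cl2, −78 °C; aqueous KNaC4H4O6 (potassium sodium tartrate) work-up
Reagents that add atoms: none
Why: Low-temperature i-Bu2AlH reduction of the α-quaternary γ-lactone stops at the aluminium hemiacetal and gives the lactol (anomeric centre uncontrolled and irrelevant); ketal and alkene are inert.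

Step 10
Reactants: 14 (3aS,7S,7aR)-4,7a-dimethyl-7-{2-[(4R,5R)-2-methyl-4,5-diphenyl-1,3-dioxolan-2-yl]propan-2-yl}-1,3,3a,6,7,7a-hexahydro-2-benzofuran-1-ol
Product: 15 {(1S,5S,6R)-6-[(E)-(2,2-dimethylhydrazinylidene)methyl]-2,6-dimethyl-5-{2-[(4R,5R)-2-methyl-4,5-diphenyl-1,3-dioxolan-2-yl]propan-2-yl}cyclohex-2-en-1-yl}methanol
Conditions: Me2NNH2 (5 equiv), AcOH (cat.), EtOH, 60 °C
Reagents that add atoms: N,N-dimethylhydrazine, CN(C)N
Why: Hydrazone formation on the open hydroxy-aldehyde tautomer of the lactol traps C1 as a base-stable aldehyde equivalent and frees the C11 hydroxyl; no stereocentre is touched.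

Step 11
Reactants: 15 {(1S,5S,6R)-6-[(E)-(2,2-dimethylhydrazinylidene)methyl]-2,6-dimethyl-5-{2-[(4R,5R)-2-methyl-4,5-diphenyl-1,3-dioxolan-2-yl]propan-2-yl}cyclohex-2-en-1-yl}methanol; 16 7-hydroxy-6,8-dimethoxy-2H-chromen-2-one (isofraxidin)
Product: 17 7-({(1S,5S,6R)-6-[(E)-(2,2-dimethylhydrazinylidene)methyl]-2,6-dimethyl-5-{2-[(4R,5R)-2-methyl-4,5-diphenyl-1,3-dioxolan-2-yl]propan-2-yl}cyclohex-2-en-1-yl}methoxy)-6,8-dimethoxy-2H-chromen-2-one
Conditions: PPh3, diisopropyl azodicarboxylate, THF, 0 °C to 40 °C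
Reagents that add atoms: none
Why: Mitsunobu etherification of the primary alcohol with the acidic 7-hydroxycoumarin forms the aryl ether at a CH2 carbon, so no stereocentre is involved; with no enone yet present the hydroxyl cannot be lost to conjugate addition.

Step 12
Reactants: 17 7-({(1S,5S,6R)-6-[(E)-(2,2-dimethylhydrazinylidene)methyl]-2,6-dimethyl-5-{2-[(4R,5R)-2-methyl-4,5-diphenyl-1,3-dioxolan-2-yl]propan-2-yl}cyclohex-2-en-1-yl}methoxy)-6,8-dimethoxy-2H-chromen-2-one
Product: 19 6,8-dimethoxy-7-{[(1S,4aS,8aR)-2,5,5,8a-tetramethyl-6-oxo-1,4,4a,5,6,8a-hexahydronaphthalen-1-yl]methoxy}-2H-chromen-2-one, via keto aldehyde 18 (not isolated)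
Conditions: 1 M HCl, THF, 40 °C; extractive work-up; then piperidine (0.5 equiv), AcOH (0.5 equiv), toluene, 70 °C
Reagents that add atoms: water, O
Why: Aqueous acid hydrolyses hydrazone and ketal to keto aldehyde 18, and the amine–acid-catalysed intramolecular aldol condensation of the methyl ketone (the only enolisable site) onto the non-enolisable aldehyde closes ring A as the cyclohexenone; C5, C9 and C10 carry no acidic hydrogen and are not affected.

**Compound list**

1 | ethyl 2,2-dimethyl-3-oxobutanoate | CCOC(=O)C(C)(C)C(C)=O | starting material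
2 | (1R,2R)-1,2-diphenylethane-1,2-diol ((R,R)-hydrobenzoin) | O[C@H](c1ccccc1)[C@H](O)c1ccccc1 | starting material
3 | (1R,2R)-1,2-diphenyl-1,2-bis(trimethylsilyloxy)ethane | C[Si](C)(C)O[C@H](c1ccccc1)[C@H](O[Si](C)(C)C)c1ccccc1 | intermediate
4 | ethyl 2-methyl-2-[(4R,5R)-2-methyl-4,5-diphenyl-1,3-dioxolan-2-yl]propanoate | CCOC(=O)C(C)(C)C1(C)O[C@H](c2ccccc2)[C@@H](c2ccccc2)O1 | intermediate
5 | 2-methyl-2-[(4R,5R)-2-methyl-4,5-diphenyl-1,3-dioxolan-2-yl]propan-1-ol | OCC(C)(C)C1(C)O[C@H](c2ccccc2)[C@@H](c2ccccc2)O1 | intermediate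
6 | 2-methyl-2-[(4R,5R)-2-methyl-4,5-diphenyl-1,3-dioxolan-2-yl]propanal | O=CC(C)(C)C1(C)O[C@H](c2ccccc2)[C@@H](c2ccccc2)O1 | intermediate
7 | ethyl 2-(triphenyl-λ5-phosphanylidene)propanoate | CCOC(=O)C(C)=P(c1ccccc1)(c1ccccc1)c1ccccc1 | starting material
8 | ethyl (2E)-2,4-dimethyl-4-[(4R,5R)-2-methyl-4,5-diphenyl-1,3-dioxolan-2-yl]pent-2-enoate | CCOC(=O)/C(C)=C/C(C)(C)C1(C)O[C@H](c2ccccc2)[C@@H](c2ccccc2)O1 | intermediate
9 | (2E)-2,4-dimethyl-4-[(4R,5R)-2-methyl-4,5-diphenyl-1,3-dioxolan-2-yl]pent-2-enoic acid | OC(=O)/C(C)=C/C(C)(C)C1(C)O[C@H](c2ccccc2)[C@@H](c2ccccc2)O1 | intermediate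
10 | (2E)-3-methylpent-2-en-4-yn-1-ol | C#C/C(C)=C/CO | starting material
11 | (2E)-3-methylpenta-2,4-dien-1-ol | C=C/C(C)=C/CO | intermediate
12 | (2E)-3-methylpenta-2,4-dien-1-yl (2E)-2,4-dimethyl-4-[(4R,5R)-2-methyl-4,5-diphenyl-1,3-dioxolan-2-yl]pent-2-enoate | C=C/C(C)=C/COC(=O)/C(C)=C/C(C)(C)C1(C)O[C@H](c2ccccc2)[C@@H](c2ccccc2)O1 | intermediate
13 | (3aS,7R,7aR)-4,7a-dimethyl-7-{2-[(4R,5R)-2-methyl-4,5-diphenyl-1,3-dioxolan-2-yl]propan-2-yl}-3a,6,7,7a-tetrahydro-2-benzofuran-1(3H)-one | O=C1OC[C@H]2C(C)=CC[C@H](C(C)(C)C3(C)O[C@H](c4ccccc4)[C@@H](c4ccccc4)O3)[C@@]12C | intermediate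
14 | (3aS,7S,7aR)-4,7a-dimethyl-7-{2-[(4R,5R)-2-methyl-4,5-diphenyl-1,3-dioxolan-2-yl]propan-2-yl}-1,3,3a,6,7,7a-hexahydro-2-benzofuran-1-ol | OC1OC[C@H]2C(C)=CC[C@H](C(C)(C)C3(C)O[C@H](c4ccccc4)[C@@H](c4ccccc4)O3)[C@@]12C | intermediate
15 | {(1S,5S,6R)-6-[(E)-(2,2-dimethylhydrazinylidene)methyl]-2,6-dimethyl-5-{2-[(4R,5R)-2-methyl-4,5-diphenyl-1,3-dioxolan-2-yl]propan-2-yl}cyclohex-2-en-1-yl}methanol | OC[C@H]1C(C)=CC[C@H](C(C)(C)C2(C)O[C@H](c3ccccc3)[C@@H](c3ccccc3)O2)[C@@]1(C)/C=N/N(C)C | intermediate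
16 | 7-hydroxy-6,8-dimethoxy-2H-chromen-2-one (isofraxidin) | COc1cc2ccc(=O)oc2c(OC)c1O | starting material
17 | 7-({(1S,5S,6R)-6-[(E)-(2,2-dimethylhydrazinylidene)methyl]-2,6-dimethyl-5-{2-[(4R,5R)-2-methyl-4,5-diphenyl-1,3-dioxolan-2-yl]propan-2-yl}cyclohex-2-en-1-yl}methoxy)-6,8-dimethoxy-2H-chromen-2-one | COc1cc2ccc(=O)oc2c(OC)c1OC[C@H]1C(C)=CC[C@H](C(C)(C)C2(C)O[C@H](c3ccccc3)[C@@H](c3ccccc3)O2)[C@@]1(C)/C=N/N(C)C | intermediate
18 | (1R,2S,6S)-2-{[(6,8-dimethoxy-2-oxo-2H-chromen-7-yl)oxy]methyl}-1,3-dimethyl-6-(2-methyl-3-oxobutan-2-yl)cyclohex-3-ene-1-carbaldehyde | COc1cc2ccc(=O)oc2c(OC)c1OC[C@H]1C(C)=CC[C@H](C(C)(C)C(C)=O)[C@@]1(C)C=O | intermediate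
19 | 6,8-dimethoxy-7-{[(1S,4aS,8aR)-2,5,5,8a-tetramethyl-6-oxo-1,4,4a,5,6,8a-hexahydronaphthalen-1-yl]methoxy}-2H-chromen-2-one | COc1cc2ccc(=O)oc2c(OC)c1OC[C@H]1C(C)=CC[C@@H]2C(C)(C)C(=O)C=C[C@]21C | target

**Step count and risks**

Total steps: 12. Longest linear sequence: 11 (steps 1–5 and 7–12, from 1).

Steps most likely to fail:

Step 8. The tether-exo transition state may compete and give the trans-fused lactone, and the trisubstituted, β-quaternary dienophile may react so slowly that thermal decomposition or intermolecular reaction overtakes the cycloaddition. Fallback: the diene geometry is changed so that only the cis ring fusion is geometrically possible. Setting out from acid 9, commercial (2Z)-3-methylpent-2-en-4-yn-1-ol F1 is semihydrogenated (H2, Pd/CaCO3 poisoned with Pb(OAc)2) to (2Z)-3-methylpenta-2,4-dien-1-ol F2, which is esterified with 9 (DCC, DMAP) to the (2Z)-dienyl ester F3. With the tether on the inside position of the diene, thermolysis of F3 can close only the cis-fused lactone and, the dienophile being unchanged, comes back to the route at 13 (again separated from its (3aR,7S,7aS) diastereomer).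

Step 11. Substitution at the β-branched primary carbon by the di-ortho-substituted phenoxide may be slow, so that the hydrazone nitrogen intercepts the alkoxyphosphonium ion or the azodicarboxylate. Fallback: a non-nucleophilic aldehyde mask and a plain alkylation replace the redox condensation. Setting out from lactol 14, condensation with MeONH2·HCl and pyridine gives the hydroxy O-methyl oxime F4; an Appel reaction (I2, PPh3, imidazole) gives the iodide F5; alkylation of 16 (Cs2CO3, DMF, 60 °C) gives the aryl ether oxime F6. Acid-catalysed exchange with excess aqueous formaldehyde (1 M HCl, THF) removes oxime ether and ketal and comes back to the route at 18.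

Step 12. Addition of the methyl ketone to the neopentyl aldehyde may be slow or the dehydration incomplete, and prolonged acid may move the C7=C8 double bond. Fallback: the ring closure is made irreversible and the elimination separate. Setting out from 18 (isolated after the acid stage), Me3SiOTf and Et3N convert the methyl ketone into its trimethylsilyl enol ether F7; intramolecular Mukaiyama aldol addition (BF3·OEt2, CH2Cl2, −78 °C) gives the β-hydroxy ketone F8; mesylation (MsCl, Et3N) to the mesylate F9 and elimination with DBU come back to the route at 19.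

**Further compounds**

F1 | step 8 | (2Z)-3-methylpent-2-en-4-yn-1-ol | C#C/C(C)=C\CO
F2 | step 8 | (2Z)-3-methylpenta-2,4-dien-1-ol | C=C/C(C)=C\CO
F3 | step 8 | (2Z)-3-methylpenta-2,4-dien-1-yl (2E)-2,4-dimethyl-4-[(4R,5R)-2-methyl-4,5-diphenyl-1,3-dioxolan-2-yl]pent-2-enoate | C=C/C(C)=C\COC(=O)/C(C)=C/C(C)(C)C1(C)O[C@H](c2ccccc2)[C@@H](c2ccccc2)O1
F4 | step 11 | {(1S,5S,6R)-6-[(E)-(methoxyimino)methyl]-2,6-dimethyl-5-{2-[(4R,5R)-2-methyl-4,5-diphenyl-1,3-dioxolan-2-yl]propan-2-yl}cyclohex-2-en-1-yl}methanol | OC[C@H]1C(C)=CC[C@H](C(C)(C)C2(C)O[C@H](c3ccccc3)[C@@H](c3ccccc3)O2)[C@@]1(C)/C=N/OC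
F5 | step 11 | O-methyl oxime of the 2-(iodomethyl)cyclohexenecarbaldehyde corresponding to F4 | IC[C@H]1C(C)=CC[C@H](C(C)(C)C2(C)O[C@H](c3ccccc3)[C@@H](c3ccccc3)O2)[C@@]1(C)/C=N/OC
F6 | step 11 | 7-aryl ether of F4 (O-methyl oxime analogue of 17) | COc1cc2ccc(=O)oc2c(OC)c1OC[C@H]1C(C)=CC[C@H](C(C)(C)C2(C)O[C@H](c3ccccc3)[C@@H](c3ccccc3)O2)[C@@]1(C)/C=N/OC
F7 | step 12 | trimethylsilyl enol ether of the methyl ketone of 18 | COc1cc2ccc(=O)oc2c(OC)c1OC[C@H]1C(C)=CC[C@H](C(C)(C)C(=C)O[Si](C)(C)C)[C@@]1(C)C=O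
F8 | step 12 | 7-{[(1S,4aS,8aR)-8-hydroxy-2,5,5,8a-tetramethyl-6-oxo-1,4,4a,5,6,7,8,8a-octahydronaphthalen-1-yl]methoxy}-6,8-dimethoxy-2H-chromen-2-one (carbinol epimers) | COc1cc2ccc(=O)oc2c(OC)c1OC[C@H]1C(C)=CC[C@@H]2C(C)(C)C(=O)CC(O)[C@]21C
F9 | step 12 | methanesulfonate of F8 | COc1cc2ccc(=O)oc2c(OC)c1OC[C@H]1C(C)=CC[C@@H]2C(C)(C)C(=O)CC(OS(C)(=O)=O)[C@]21C
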